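Spent catalyst cannot return to the round, since the candidate step between free catalyst and impurity runs one way, one impurity per catalyst. So I write the balance of the smaller charge in that step, its limiting reagent. In eta, c impurity of 0.60 mM lies below the 1.20 mM of catalyst charged, and in delta c impurity of 0.43 mM lies below it too. Assuming the impurity is used up early, the working catalyst, meaning catalyst charged minus c impurity at the start, is 0.600 mM in eta and 0.770 mM in delta.

| setting | green | grey | eta | delta |
|---|---|---|---|---|
| starting material | 1.2 M | 1.2 M | 1.2 M | 1.2 M |
| coupling partner | 0.60 equiv | 0.60 equiv | 0.600 equiv | 0.600 equiv |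
| precatalyst | 0.1 mol% | 0.1 mol% | 0.1 mol% | 0.1 mol% |
| impurity | 0.46 mM | 0.53 mM | 0.60 mM | 0.43 mM |
| temperature | 114 °C | 122 °C | 125 °C | 110 °C |
| remark | run made earlier | run made earlier |  |  |
| time |  |  | 12 min | 12 min |

| run | time / min | product / % |
|---|---|---|
| green | 1.33 | 0.7 |
| green | 2.50 | 2.3 |
| green | 4.00 | 5.0 |
| green | 5.00 | 7.3 |
| green | 6.00 | 9.0 |
| grey | 0.250 | 0 |
| grey | 0.500 | 0.3 |
| grey | 0.833 | 1.2 |
| grey | 1.50 | 3.3 |
| grey | 3.00 | 7.6 |

(standard deviation of a reading: 0.3 percentage points)

* which one finishes higher in amount of product, in percent of the starting material charged ("neither" within 2 percentage points) (eta / delta / neither)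
* amount of product at the end, in percent of the starting material charged, eta
* amount of product at the end, in percent of the starting material charged, delta

- candidate steps: starting material + free catalyst -> catalyst intermediate A; catalyst intermediate A <-> catalyst intermediate B; coupling partner + catalyst intermediate B -> catalyst intermediate C; catalyst intermediate C -> catalyst intermediate D; catalyst intermediate D -> free catalyst + product; free catalyst + impurity -> spent catalyst; precatalyst -> free catalyst

What does a unit of working catalyst give at each temperature, if the rate follows it? Past its lag, the green run gains 0.0191 min⁻¹ of the charge on 0.740 mM of working catalyst. The grey run gains 0.0287 min⁻¹ on 0.670 mM. Per unit of working catalyst, then, grey reads 1.65 times green, and I put that factor down to temperature.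

What does this give at the new temperatures? Scaling the factor geometrically with temperature, I reckon 0.0310 min⁻¹ for eta and 0.0155 min⁻¹ for delta, so I expect eta to run twice as fast as delta, although its working catalyst is smaller.

How much does the lag take away? Read back from the curves, it is 1.30 min in green and 0.349 min in grey. Scaling it the same way, I expect 36.5% for eta and 14.7% for delta at 12 min, a gap of 22 percentage points, wider than the margin.

The forecast, reading the “impurity as titrating catalyst”, names eta, with 33% there, lower than my eta figure, and 14% in delta.

Eta gives 36.0% and delta 14.4%, so eta finishes higher.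

    starting material + free catalyst → catalyst intermediate A (k = 1.60 L mol⁻¹ s⁻¹, Ea = 76.0 kJ mol⁻¹)
    catalyst intermediate A ⇌ catalyst intermediate B (K = 0.320, k = 2.30 s⁻¹, Ea = 82.0 kJ mol⁻¹, ΔH = 17.0 kJ mol⁻¹)
    coupling partner + catalyst intermediate B → catalyst intermediate C (k = 22.0 L mol⁻¹ s⁻¹, Ea = 47.0 kJ mol⁻¹)
    catalyst intermediate C → catalyst intermediate D (k = 1.50 s⁻¹, Ea = 102 kJ mol⁻¹)
    catalyst intermediate D → free catalyst + product (k = 1.80 s⁻¹, Ea = 98.0 kJ mol⁻¹)
    free catalyst + impurity → spent catalyst (k = 39.0 L mol⁻¹ s⁻¹, Ea = 63.0 kJ mol⁻¹)
    precatalyst → free catalyst (k = 0.00520 s⁻¹, Ea = 117 kJ mol⁻¹)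
    (constants at 110 °C)

At 12.0 min in eta, spent catalyst is 50.0% of the catalyst charged and the impurity is down to 0.00876% of its own charge. The forms still in the round sum to 50.0%, against a working catalyst of 50.0% of the charge. In delta at 120 min, coupling partner is at 0% and product at 60.0%. There the working catalyst, 64.2% of the charge, stands as catalyst intermediates A and B, 64.2% together, beside 35.8% spent.

The data were generated by integration from invented constants; noise was put on by code.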